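**Assumption:** bulk rosemary-derived (+)-carnosic acid is taken as the commercial chiral starting material. Compound 6 is listed as the open keto-alcohol, although it may sit partly as its 7,10-hemiketal.

## Retrosynthetic overview

1. Komaroviquinone (7) ⇐ keto-alcohol 6 by arene → methoxy-p-quinone oxidation; the 7,10-hemiketal bridge and the C7 stereocentre then form spontaneously (oxa-bridge is the last ring).
2. 6 ⇐ 10β-hydroxy-icetexane 5 by oxidation of the C7 benzylic CH2.
3. 5 ⇐ abietane C20 mesylate 4 by a light-driven 1,2-aryl shift (C9 moves from C10 to C20, ring B 6 → 7) with water capture at C10. This forms the key C9–C20 and C10–O bonds and sets C10.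
4. 4 ⇐ (+)-carnosic acid (1), which supplies ring A, the arene and the C5 stereocentre; its C20 carboxyl becomes the inserted CH2.
5. Ring order: rings A and C are bought; the seven-membered ring comes from ring expansion (step 4); the oxa-bridge closes in step 6.

## Route

**Step 1**
Reactants: 1, (+)-carnosic acid
Product: 2, methyl 11,12-di-O-methylcarnosate
Conditions: MeI (6 equiv), K2CO3, degassed acetone, 45 °C, Ar
Reagents that add atoms: iodomethane, CI
Why: Exhaustive Williamson O-alkylation and carboxylate alkylation under oxygen-free conditions protects the air-sensitive catechol and gives a reducible ester; no stereocentre is touched.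

**Step 2**
Reactants: 2, methyl 11,12-di-O-methylcarnosate
Product: 3, 11,12-dimethoxyabieta-8,11,13-trien-20-ol
Conditions: LiAlH4, THF, reflux
Reagents that add atoms: none
Why: Hydride reduction of the hindered neopentyl ester to the primary alcohol; aryl methyl ethers and both stereocentres are inert.

**Step 3**
Reactants: 3, 11,12-dimethoxyabieta-8,11,13-trien-20-ol
Product: 4, 11,12-dimethoxyabieta-8,11,13-trien-20-yl methanesulfonate
Conditions: MsCl, Et3N, CH2Cl2, −10 °C; cold work-up, used directly
Reagents that add atoms: methanesulfonyl chloride, CS(=O)(=O)Cl
Why: O-sulfonylation via sulfene tolerates the neopentyl hindrance, and SN2 at C20 is impossible, so the mesylate survives at low temperature.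

**Step 4 (key step)**
Reactants: 4, the C20 mesylate
Product: 5, (5S,10S)-11,12-dimethoxy-9(10→20)-abeo-abieta-8,11,13-trien-10-ol
Conditions: hν (254 nm, quartz), MeCN/H2O 3:2, NaHCO3, Ar, 5–10 °C, 5 mM
Reagents that add atoms: water, O
Why: Proposed new method: the S1 state of the 1,2-dimethoxyarene (excited-state oxidation potential about −2.8 V) transfers an electron into the antiperiplanar C20–OMs σ*, mesylate leaves, and the aryl radical cation/C20 radical pair collapses to the aryl-bridged (phenonium) ion, i.e. a photo-Wagner–Meerwein 1,2-aryl shift that forms C9–C20 and expands ring B; water then opens the bridged ion at tertiary C10 anti to the migrating aryl, on the β-face vacated by C20, so the 10β-OH (10S, trans to H-5) is set by the bought C10/C5 configuration and C5 is untouched; the closest known reaction types are the photosolvolysis and photo-Wagner–Meerwein rearrangement of β-(methoxyaryl)alkyl mesylates and chlorides through excited-state aryl participation, and the thermal cationic rearrangement of 20-sulfonyloxy-abietanes to icetexenes; it has not been shown for a neopentyl terpenoid ring expansion with hydrative capture.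

**Step 5**
Reactants: 5, the 10β-hydroxy-icetexane
Product: 6, (5S,10S)-10-hydroxy-11,12-dimethoxy-9(10→20)-abeo-abieta-8,11,13-trien-7-one
Conditions: CrO3, 3,5-dimethylpyrazole, CH2Cl2, −20 → 0 °C
Reagents that add atoms: chromium trioxide, O=[Cr](=O)=O
Why: Cr(VI) benzylic C–H oxidation favours C7 (para to the 12-OMe, unhindered) over C20 (neopentyl, next to quaternary C10); the tertiary 10-OH is inert and no stereocentre changes.

**Step 6**
Reactants: 6, the keto-alcohol
Product: 7, (+)-komaroviquinone
Conditions: CAN (3.5 equiv), MeCN/H2O 2:1, 0 °C, 15 min, in the dark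
Reagents that add atoms: water, O
Why: CAN oxidation of the electron-rich hemiketal tautomer gives an arene radical cation that water captures at C14 (the only free ring position, para to the 11-OMe); oxidative demethylation of the resulting p-methoxyphenol gives the 12-methoxy-11,14-quinone, and the 10β-OH adds to the now strongly electrophilic C7 carbonyl so that the tether fixes C7 as S. The product is light-sensitive, hence the dark work-up.

## Compound list

1 | (+)-carnosic acid, (5S,10R)-11,12-dihydroxyabieta-8,11,13-trien-20-oic acid (H-5 α, CO2H β) | CC(C)C1=C(C(=C2C(=C1)CC[C@@H]3[C@@]2(CCCC3(C)C)C(=O)O)O)O | starting material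

2 | methyl (5S,10R)-11,12-dimethoxyabieta-8,11,13-trien-20-oate | CC(C)C1=C(C(=C2C(=C1)CC[C@@H]3[C@@]2(CCCC3(C)C)C(=O)OC)OC)OC | intermediate

3 | (5S,10R)-11,12-dimethoxyabieta-8,11,13-trien-20-ol | CC(C)C1=C(C(=C2C(=C1)CC[C@@H]3[C@@]2(CCCC3(C)C)CO)OC)OC | intermediate

4 | (5S,10R)-11,12-dimethoxyabieta-8,11,13-trien-20-yl methanesulfonate | CC(C)C1=C(C(=C2C(=C1)CC[C@@H]3[C@@]2(CCCC3(C)C)COS(C)(=O)=O)OC)OC | intermediate

5 | (5S,10S)-11,12-dimethoxy-9(10→20)-abeo-abieta-8,11,13-trien-10-ol (10-OH β, trans to H-5 α; C20 is the CH2 between C9 and C10) | COc1c(OC)c2C[C@@]3(O)CCCC(C)(C)[C@@H]3CCc2cc1C(C)C | intermediate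

6 | (5S,10S)-10-hydroxy-11,12-dimethoxy-9(10→20)-abeo-abieta-8,11,13-trien-7-one (equilibrates with its 7,10-hemiketal) | COc1c(OC)c2C[C@@]3(O)CCCC(C)(C)[C@@H]3CC(=O)c2cc1C(C)C | intermediate

7 | (+)-komaroviquinone, (5S,7S,10S) | COC1=C(C(C)C)C(=O)C2=C(C[C@@]34CCCC(C)(C)[C@@H]3C[C@]2(O)O4)C1=O | target

## Summary

Total steps: 6. Longest linear sequence: 6.

Steps most likely to fail, with fallbacks:

1. **Step 4 (proposed new photochemical ring expansion).** Risks are low quantum efficiency, E1 loss to icetexa-dienes, or unrearranged return to 3. Fallback (known chemistry): heat 4 in pyridine to effect the ground-state cationic rearrangement to the Δ1(10)-icetexene, then epoxidise and open the epoxide with LiAlH4 to install the 10-OH. This costs two extra steps.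

2. **Step 6 (direct oxidation of a p-unsubstituted dimethoxyarene to the methoxy-p-quinone).** Risks are o-quinone formation or low conversion. Fallback: change the phenol plan to a Teuber oxidation. Start with selective 12-O-methylation of carnosic acid and protect the 11-OH as a MOM ether; carry this through steps 2–5, remove the MOM group with acid, and oxidise the free 11-phenol with Fremy's salt to the 11,14-quinone.

3. **Step 5 (C7 benzylic oxidation beside a tertiary alcohol).** Risks are C20 oxidation, 7,10-ether formation or dehydration. Fallback: buy the C7 oxygen by starting from carnosol. Dimethylate, reduce the lactone with LiAlH4 to the 7β,20-diol, oxidise the benzylic alcohol with MnO2 to the 7-ketone, mesylate C20, and ring-expand by solvolysis to reach 6 without any late C–H oxidation.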